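**Plan**

1. Labdane numbering is used: ring A = C1–C5, C10; ring B = C5–C10; oxolane = C9, C11–C13, O; dihydrofuran = C13–C16, O. The target is (5S,6S,8S,9R,10S,13R)-6-acetoxy-9,13:15,16-diepoxylabd-14-en-7-one.
2. Cuts: the C14=C15–O enol ether (from a lactol made from an allyl group and the C16 hydroxyl); C8–C9 (ring B); C7–C8 (ethyl Grignard); C5–H/C6–O and C5–C6 (from the ring-A ketone); C11–C12 (acetylide + epoxide); C10–C9 (allylic alkylation).
3. Enabling feature: C9 is an ether carbon β to the C7 ketone, and O6 and O13 both sit 1,4 to C9. A C9 ketone can therefore be stored as a bis-oxolane spiroketal (C6–O–C9–O–C13); once its C9–O6 bond is ionised, C9 is handed to the enol carbon C8.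
4. Forward order: ring-A ketone → quaternary C10 → C9 alkyne → union with the C12–C16 epoxide → C6/C7 chain → C9 ketal (first oxolane) → C5–H/C6–OH → spiroketal (second, temporary oxolane) → ethyl ketone → ring B by the spiroketal-to-carbocycle switch → acetate → dihydrofuran.
5. Stereochemistry: C10 from the Pd/PHOX alkylation; C13 from Sharpless epoxidation; C5 from hydrogen delivery anti to the axial methyls of ring A; C6 by equilibration inside the spiroketal; C9 and C8 in the key step (chair; C8 is also the thermodynamic epimer).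

Key step: step 15

Assumption: the facial sense of the PHOX-controlled allylation of 2 is taken to follow that of the 2-methylcyclohexanone series, so that (R)-t-Bu-PHOX gives (R)-3; if the sense is opposite, the (S)-ligand is used.

**Route**

Step 1
Reactants: 1 2,2,6-trimethylcyclohexan-1-one
Product: 2 allyl 2,6,6-trimethylcyclohex-1-en-1-yl carbonate
Conditions: LiN(SiMe3)2, TMEDA, THF, 0 °C; then allyl chloroformate, −78 °C → rt
Reagents that add atoms: allyl chloroformate, C=CCOC(=O)Cl
Why: The ketone has a single enolisable position, so the lithium enolate forms regiospecifically and is O-acylated by the chloroformate to the tetrasubstituted enol carbonate (enolate O-acylation).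

Step 2
Reactants: 2 allyl 2,6,6-trimethylcyclohex-1-en-1-yl carbonate
Product: 3 (R)-2-allyl-2,6,6-trimethylcyclohexan-1-one
Conditions: Pd2(dba)3 (2.5 mol %), (R)-t-Bu-PHOX (6 mol %), THF, 25 °C
Reagents that add atoms: none
Why: Decarboxylative asymmetric allylic alkylation (Tsuji–Trost type) of the enol carbonate creates the quaternary C10 centre, the chiral PHOX ligand on palladium selecting the enolate face, a transformation with close precedent on this substrate type.

Step 3
Reactants: 3 (R)-2-allyl-2,6,6-trimethylcyclohexan-1-one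
Product: 4 (R)-2,6,6-trimethyl-2-[(E)-prop-1-en-1-yl]cyclohexan-1-one
Conditions: RuHCl(CO)(PPh3)3 (5 mol %), toluene, 80 °C
Reagents that add atoms: none
Why: Ruthenium hydride-catalysed olefin isomerisation moves the double bond one position inward and stops there because C10 is quaternary.

Step 4
Reactants: 4 (R)-2,6,6-trimethyl-2-[(E)-prop-1-en-1-yl]cyclohexan-1-one
Product: 5 (R)-1,3,3-trimethyl-2-oxocyclohexane-1-carbaldehyde
Conditions: O3, CH2Cl2, −78 °C; then PPh3, −78 °C → rt
Reagents that add atoms: ozone, [O-][O+]=O
Why: Ozonolysis with reductive work-up cleaves the only C=C bond to the non-enolisable aldehyde (C9), the hindered ketone being inert.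

Step 5
Reactants: 5 (R)-1,3,3-trimethyl-2-oxocyclohexane-1-carbaldehyde
Product: 6 (R)-2-ethynyl-2,6,6-trimethylcyclohexan-1-one
Conditions: TMSCHN2, n-BuLi, THF, −78 °C; then 5, −78 °C → rt
Reagents that add atoms: (trimethylsilyl)diazomethane, C[Si](C)(C)C=[N+]=[N-]
Why: Colvin rearrangement: the lithiated diazo reagent adds only to the aldehyde, loss of silanolate and N2 gives an alkylidene carbene whose 1,2-hydrogen shift delivers the alkyne, and the aprotic conditions avoid base-induced deformylation of the β-keto aldehyde.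

Step 6
Reactants: 7 prop-2-yn-1-ol
Product: 8 2-methylidenepent-4-en-1-ol
Conditions: allylmagnesium bromide (2.5 equiv), CuI (10 mol %), Et2O/THF, −20 °C → rt; NH4Cl aq.
Reagents that add atoms: allylmagnesium bromide, C=CC[Mg]Br
Why: Alkoxide-directed carbomagnesiation of the propargylic alcohol places the allyl group on the internal alkyne carbon through a chelated magnesium alkoxide, giving the 2-substituted allylic alcohol after protonation.

Step 7
Reactants: 8 2-methylidenepent-4-en-1-ol
Product: 9 [(R)-2-allyloxiran-2-yl]methanol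
Conditions: Ti(Oi-Pr)4 (10 mol %), D-(−)-diisopropyl tartrate (12 mol %), t-BuOOH, 4 Å MS, CH2Cl2, −20 °C
Reagents that add atoms: tert-butyl hydroperoxide, CC(C)(C)OO
Why: Sharpless asymmetric epoxidation oxidises only the allylic-alcohol double bond, and the D-(−)-tartrate/titanium catalyst selects the face that gives the (R)-epoxide, which fixes the future C13 centre.

Step 8
Reactants: 9 [(R)-2-allyloxiran-2-yl]methanol
Product: 10 (S)-2-allyl-2-[(tert-butyldimethylsilyloxy)methyl]oxirane
Conditions: TBSCl, imidazole, CH2Cl2, 0 °C → rt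
Reagents that add atoms: tert-butyldimethylsilyl chloride, CC(C)(C)[Si](C)(C)Cl
Why: Imidazole-mediated silylation protects the primary (C16) hydroxyl without touching the epoxide; the descriptor changes only through the priority rules.

Step 9
Reactants: 6 (R)-2-ethynyl-2,6,6-trimethylcyclohexan-1-one; 10 (S)-2-allyl-2-[(tert-butyldimethylsilyloxy)methyl]oxirane
Product: 12 (R)-2-[(S)-4-hydroxy-4-[(tert-butyldimethylsilyloxy)methyl]hept-6-en-1-yn-1-yl]-2,6,6-trimethylcyclohexan-1-one, via lithium acetylide 11 (not isolated)
Conditions: n-BuLi, THF, −78 °C; BF3·OEt2; then 10, −78 °C; NH4Cl aq.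
Reagents that add atoms: none
Why: BF3-promoted opening of the 2,2-disubstituted epoxide by the acetylide (Yamaguchi alkynylation) occurs at the CH2 carbon in SN2 fashion, so C13 keeps its configuration, and the hindered non-enolisable ring ketone does not interfere.

Step 10
Reactants: 12 (R)-2-[(S)-4-hydroxy-4-[(tert-butyldimethylsilyloxy)methyl]hept-6-en-1-yn-1-yl]-2,6,6-trimethylcyclohexan-1-one
Product: 13 (2R)-1-(ethoxyethynyl)-2-[(S)-4-hydroxy-4-[(tert-butyldimethylsilyloxy)methyl]hept-6-en-1-yn-1-yl]-2,6,6-trimethylcyclohexan-1-ol (both C5 epimers)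
Conditions: ethoxyacetylene, n-BuLi (3 equiv each), THF, −78 °C; then 12, −78 → 0 °C
Reagents that add atoms: ethoxyacetylene, CCOC#C
Why: 1,2-Addition of the small lithium ethoxyacetylide to the hindered but non-enolisable ketone should proceed while the C13 alkoxide is a spectator, and the new carbinol configuration is irrelevant because it is erased in step 11.

Step 11
Reactants: 13 ethoxyalkynyl carbinol
Product: 14 ethyl 2-[2-(2-ethoxy-5-allyl-5-[(tert-butyldimethylsilyloxy)methyl]oxolan-2-yl)-2,6,6-trimethylcyclohexylidene]acetate (C10 and C13 as in 12; C9 epimers; both alkene isomers)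
Conditions: Ph3PAuNTf2 (5 mol %), EtOH/CH2Cl2 (1:4), rt
Reagents that add atoms: ethanol, CCO
Why: The gold catalyst first effects Meyer–Schuster rearrangement of the ethoxyalkynyl carbinol to the unsaturated ester (no β-hydrogen exists for a Rupe pathway) and then 5-endo-dig addition of the tertiary homopropargylic hydroxyl to C9 followed by ethanol addition, turning the alkyne into a bulky sp3 mixed ketal, the hydroxyl being a better nucleophile for the activated alkyne than the monosubstituted allyl group.

Step 12
Reactants: 14 enoate ketal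
Product: 15 ethyl 2-hydroxy-2-[2-(2-ethoxy-5-allyl-5-[(tert-butyldimethylsilyloxy)methyl]oxolan-2-yl)-2,6,6-trimethylcyclohexyl]acetate with H5 trans to the C10 methyl (C6 and C9 epimers)
Conditions: Mn(dpm)3 (10 mol %), PhSiH3, O2 (1 atm), i-PrOH/CH2Cl2, 0 °C → rt
Reagents that add atoms: dioxygen, O=O
Why: Mukaiyama-type reductive α-hydroxylation (metal-hydride hydrogen-atom transfer to the β-carbon C5, O2 capture of the C6 radical): with the bulky C9 ketal equatorial and the C10 methyl axial, hydrogen reaches C5 anti to the two syn-axial methyls, setting H5 trans to the C10 methyl, while the C6 mixture is corrected in step 14 and the electron-poor conjugated alkene should react ahead of the isolated allyl group.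

Step 13
Reactants: 15 α-hydroxy ester
Product: 16 ethyl 6,9:9,13-diepoxy spiroketal ester (1,6-dioxaspiro[4.4]nonane with the C6–O–C9 oxolane trans-fused to ring A; C6 and C9 epimers)
Conditions: camphorsulfonic acid (5 mol %), 4 Å MS, CH2Cl2, rt
Reagents that add atoms: none
Why: Acid-catalysed transketalisation: loss of ethanol gives the C9 oxocarbenium ion, which the C6 hydroxyl captures in a 5-exo closure because C6 and C9 are trans-diequatorial on ring A.

Step 14
Reactants: 16 spiroketal ester
Product: 18 spiroketal ethyl ketone (propanoyl on C6 cis to H5), via Weinreb amide 17 (not isolated)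
Conditions: MeNHOMe·HCl, i-PrMgCl, THF, −20 °C; then EtMgBr, 0 °C; NH4Cl aq.; then K2CO3, MeOH, rt
Reagents that add atoms: ethylmagnesium bromide, CC[Mg]Br
Why: One-pot Weinreb amidation and Grignard addition gives the ethyl ketone without over-addition (stable magnesium chelate), and base then equilibrates the epimerisable C6 centre to the isomer with the propanoyl group cis to H5 and trans to the quaternary C4 on the oxolane, which is the arrangement that becomes the 6β-oxygen of the target.

Step 15
Reactants: 18 spiroketal ethyl ketone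
Product: 21 6β-hydroxy-7-oxo-9α,13-epoxy decalin (ring B closed; 8α-methyl; C13 bears allyl and CH2OTBS), via enol silane 19 (not isolated), via silyl ether 20 (not isolated)
Conditions: TMSOTf (2.5 equiv), i-Pr2NEt (1.5 equiv), CH2Cl2, −78 → −20 °C; then 1 M HCl, THF, 0 °C
Reagents that add atoms: none
Why: TMSOTf/i-Pr2NEt first turns the ethyl ketone into the (Z)-enol silane 19 at the unhindered C8 methylene, then excess TMSOTf silylates the ketal oxygen O6 and breaks the trans-fused C9–O6 bond to give the C9 oxocarbenium ion stabilised by O13, which C8 attacks while the silyl group ends on O6 (19 → 20 is an isomerisation). The closest known reaction type is the TMSOTf-promoted Mukaiyama aldol-type addition of enol silanes to ketals, here intramolecular and with opening of the ketal ring, an O-to-C ring switch akin to the Ferrier carbocyclisation. Ring B closes in the 6-(enolendo)-exo-trig mode through a chair, and no other ring is formed (the C6–O–C9 oxolane is the one that opens). C9 is set in the C–C bond formation, the chair placing the smaller ring oxygen O13 axial (α, anti to the axial C10 methyl) and the C11 methylene equatorial, and C8 is set by the (Z)-enol geometry, which puts the methyl equatorial (α), the arrangement also favoured thermodynamically next to the ketone; C6 is not touched, so its oxygen emerges as the axial 6β-hydroxyl. The step needs ionisation of C9–O6 rather than C9–O13 and attack by C8 rather than by the allyl group: O6 is the less hindered oxygen, cleavage of C9–O13 is non-productive and reversible (C8 could then only close a strained 5-(enolendo)-endo ring), and the enol silane is far more nucleophilic than a monosubstituted alkene. Cold dilute acid in the work-up removes the trimethylsilyl group from O6 without enolising the ketone toward C6.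

Step 16
Reactants: 21 6β-hydroxy ketone
Product: 22 6β-acetoxy ketone (C16 O-TBS; C13 allyl)
Conditions: Ac2O, DMAP, pyridine, CH2Cl2, rt → 40 °C
Reagents that add atoms: acetic anhydride, CC(=O)OC(C)=O
Why: DMAP-catalysed acetylation esterifies the hindered axial hydroxyl, and C6 should hold because its hydrogen is equatorial and poorly aligned for enolisation.

Step 17
Reactants: 22 6β-acetoxy ketone
Product: 23 C16 primary alcohol
Conditions: Bu4NF, AcOH, THF, 0 °C → rt
Reagents that add atoms: none
Why: Fluoride cleaves the primary silyl ether, with acetic acid buffering to prevent enolisation or acyl transfer of the α-acetoxy ketone.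

Step 18
Reactants: 23 C16 primary alcohol
Product: 25 15-hydroxy-15,16-epoxy lactol (both anomers), via hydroxy aldehyde 24 (not isolated)
Conditions: O3, CH2Cl2, −78 °C; then PPh3, −78 °C → rt
Reagents that add atoms: ozone, [O-][O+]=O
Why: Ozonolysis of the only C=C bond gives the C15 aldehyde, which the C16 hydroxyl traps at once as the five-membered lactol.

Step 19
Reactants: 25 lactol
Product: 27 (5S,6S,8S,9R,10S,13R)-6-acetoxy-9,13:15,16-diepoxylabd-14-en-7-one (CNP0224709.1), via anomeric mesylate 26 (not isolated)
Conditions: MsCl, Et3N (5 equiv), CH2Cl2, −40 → 0 °C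
Reagents that add atoms: none
Why: Sulfonylation of the anomeric hydroxyl and amine-promoted elimination (lactol-to-glycal dehydration) gives the 2,3-dihydrofuran, excess base being kept throughout because the spiro enol ether would ionise at C13–O and aromatise to the furan under acid.

**Compound list**

1 | 2,2,6-trimethylcyclohexan-1-one (racemic) | CC1CCCC(C)(C)C1=O | starting material
2 | allyl 2,6,6-trimethylcyclohex-1-en-1-yl carbonate | C=CCOC(=O)OC1=C(C)CCCC1(C)C | intermediate
3 | (R)-2-allyl-2,6,6-trimethylcyclohexan-1-one | C=CC[C@@]1(C)CCCC(C)(C)C1=O | intermediate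
4 | (R)-2,6,6-trimethyl-2-[(E)-prop-1-en-1-yl]cyclohexan-1-one | C/C=C/[C@@]1(C)CCCC(C)(C)C1=O | intermediate
5 | (R)-1,3,3-trimethyl-2-oxocyclohexane-1-carbaldehyde | O=C[C@@]1(C)CCCC(C)(C)C1=O | intermediate
6 | (R)-2-ethynyl-2,6,6-trimethylcyclohexan-1-one | C#C[C@@]1(C)CCCC(C)(C)C1=O | intermediate
7 | prop-2-yn-1-ol | C#CCO | starting material
8 | 2-methylidenepent-4-en-1-ol | C=CCC(=C)CO | intermediate
9 | [(R)-2-allyloxiran-2-yl]methanol | C=CC[C@@]1(CO)CO1 | intermediate
10 | (S)-2-allyl-2-[(tert-butyldimethylsilyloxy)methyl]oxirane | C=CC[C@@]1(CO[Si](C)(C)C(C)(C)C)CO1 | intermediate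
11 | lithium acetylide of 6 | [Li]C#C[C@@]1(C)CCCC(C)(C)C1=O | intermediate
12 | (R)-2-[(S)-4-hydroxy-4-[(tert-butyldimethylsilyloxy)methyl]hept-6-en-1-yn-1-yl]-2,6,6-trimethylcyclohexan-1-one | C=CC[C@@](O)(CO[Si](C)(C)C(C)(C)C)CC#C[C@@]1(C)CCCC(C)(C)C1=O | intermediate
13 | ethoxyalkynyl carbinol (ethoxyethynyl and OH on C5, both epimers) | CCOC#CC1(O)C(C)(C)CCC[C@]1(C)C#CC[C@@](O)(CC=C)CO[Si](C)(C)C(C)(C)C | intermediate
14 | enoate ketal (ethyl cyclohexylideneacetate; 2-ethoxyoxolane at C9; C9 epimers, both alkene isomers) | CCOC(=O)C=C1C(C)(C)CCC[C@]1(C)C1(OCC)CC[C@@](CC=C)(CO[Si](C)(C)C(C)(C)C)O1 | intermediate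
15 | α-hydroxy ester (H5 trans to C10 methyl; C6 and C9 epimers) | CCOC(=O)C(O)[C@H]1C(C)(C)CCC[C@]1(C)C1(OCC)CC[C@@](CC=C)(CO[Si](C)(C)C(C)(C)C)O1 | intermediate
16 | spiroketal ethyl ester (C6–O–C9–O–C13 bis-oxolane; C6 and C9 epimers) | CCOC(=O)C1OC2(CC[C@@](CC=C)(CO[Si](C)(C)C(C)(C)C)O2)[C@@]2(C)CCCC(C)(C)[C@H]12 | intermediate
17 | Weinreb amide of 16 | CON(C)C(=O)C1OC2(CC[C@@](CC=C)(CO[Si](C)(C)C(C)(C)C)O2)[C@@]2(C)CCCC(C)(C)[C@H]12 | intermediate
18 | spiroketal ethyl ketone (propanoyl on C6 cis to H5; C9 epimers) | CCC(=O)[C@H]1OC2(CC[C@@](CC=C)(CO[Si](C)(C)C(C)(C)C)O2)[C@@]2(C)CCCC(C)(C)[C@H]12 | intermediate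
19 | (Z)-trimethylsilyl enol ether of 18 | C/C=C(\O[Si](C)(C)C)[C@H]1OC2(CC[C@@](CC=C)(CO[Si](C)(C)C(C)(C)C)O2)[C@@]2(C)CCCC(C)(C)[C@H]12 | intermediate
20 | 6-O-trimethylsilyl ether of 21 | C[Si](C)(C)O[C@@H]1C(=O)[C@@H](C)[C@]2(CC[C@@](CC=C)(CO[Si](C)(C)C(C)(C)C)O2)[C@@]2(C)CCCC(C)(C)[C@H]12 | intermediate
21 | 6β-hydroxy-7-oxo-9α,13-epoxy decalin (8α-methyl; C13 allyl and CH2OTBS) | O[C@@H]1C(=O)[C@@H](C)[C@]2(CC[C@@](CC=C)(CO[Si](C)(C)C(C)(C)C)O2)[C@@]2(C)CCCC(C)(C)[C@H]12 | intermediate
22 | 6β-acetate of 21 | CC(=O)O[C@@H]1C(=O)[C@@H](C)[C@]2(CC[C@@](CC=C)(CO[Si](C)(C)C(C)(C)C)O2)[C@@]2(C)CCCC(C)(C)[C@H]12 | intermediate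
23 | C16 primary alcohol (desilylated 22) | CC(=O)O[C@@H]1C(=O)[C@@H](C)[C@]2(CC[C@@](CC=C)(CO)O2)[C@@]2(C)CCCC(C)(C)[C@H]12 | intermediate
24 | C15 aldehyde with free C16 hydroxyl | CC(=O)O[C@@H]1C(=O)[C@@H](C)[C@]2(CC[C@@](CC=O)(CO)O2)[C@@]2(C)CCCC(C)(C)[C@H]12 | intermediate
25 | lactol (15-hydroxy-15,16-epoxy; both anomers) | CC(=O)O[C@@H]1C(=O)[C@@H](C)[C@]2(CC[C@]3(CC(O)OC3)O2)[C@@]2(C)CCCC(C)(C)[C@H]12 | intermediate
26 | anomeric mesylate of 25 | CC(=O)O[C@@H]1C(=O)[C@@H](C)[C@]2(CC[C@]3(CC(OS(C)(=O)=O)OC3)O2)[C@@]2(C)CCCC(C)(C)[C@H]12 | intermediate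
27 | (5S,6S,8S,9R,10S,13R)-6-acetoxy-9,13:15,16-diepoxylabd-14-en-7-one | CC(=O)O[C@@H]1C(=O)[C@@H](C)[C@]2(CC[C@]3(C=COC3)O2)[C@@]2(C)CCCC(C)(C)[C@H]12 | target

**Step count and risks**

Total step count: 19. Longest linear sequence: 16 (steps 1–5 and 9–19).

Steps most likely to fail:

1. Step 15. The C–C bond formation may show poor facial selectivity at C9 (the two chair arrangements of the spiro oxolane differ only modestly in energy), or the oxocarbenium ion may be diverted by proton loss or capture by the allyl group. The fallback sets out from 18 and returns at 21, and sets C9 by thermodynamically controlled C–O rather than kinetically controlled C–C bond formation. Heating 18 with TsOH in benzene opens the spiroketal, lets the C8 enol add to C9 and eliminates the C13 oxygen from the β-alkoxy ketone, an intramolecular aldol condensation that should give the Δ8(9)-en-7-one diol F1. Catalytic t-BuOK in t-BuOH/THF should then bring about 5-exo-trig oxa-Michael addition of the tertiary C13 hydroxyl to C9 (axial attack anti to the C10 methyl, C8 protonated to the equatorial methyl) to give 21.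

2. Step 12. Hydrogen-atom transfer may also occur to the isolated allyl double bond, the radical may be over-reduced, or facial discrimination at C5 may be insufficient. The fallback sets out from 14 and returns at 15 by a polar two-step sequence. Conjugate reduction with [(Ph3P)CuH]6 (catalytic) and polymethylhydrosiloxane, which leaves isolated alkenes alone and should deliver hydride to C5 from the same open face, gives the saturated ester F2. Its potassium enolate (KN(SiMe3)2, −78 °C) is then hydroxylated at C6 with 2-(phenylsulfonyl)-3-phenyloxaziridine to give 15.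

3. Step 11. The gold-activated alkyne may be diverted into enyne cycloisomerisation with the allyl group, or the 5-endo attack at the hindered C9 may be slow. The fallback sets out from 6 and returns at 14, keeping C9 at the ketone level and avoiding a π-acid in the presence of the alkene. Hydration of the terminal alkyne of 6 (Ph3PAuNTf2, MeOH/H2O, before any alkene is present) gives (R)-2-acetyl-2,6,6-trimethylcyclohexan-1-one F3. Its lithium enolate (LiN(i-Pr)2, −78 °C; only C11 is enolisable) opens epoxide 10 at the CH2 carbon under Sc(OTf)3 promotion, and the γ-hydroxy ketone closes to the lactol F4. Ethanol and camphorsulfonic acid give the ethyl ketal F5; lithium ethoxyacetylide adds to the ring ketone to give the ethoxyalkynyl carbinol F6; and Sc(OTf)3-catalysed Meyer–Schuster rearrangement in EtOH/CH2Cl2 gives 14.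

Further compounds
F1 | step 15 | Δ8(9)-en-7-one with free 6β- and 13-hydroxyls (C13 allyl and CH2OTBS) | O[C@@H]1C(=O)C(C)=C(CC[C@@](O)(CC=C)CO[Si](C)(C)C(C)(C)C)[C@@]2(C)CCCC(C)(C)[C@H]12
F2 | step 12 | saturated ethyl ester (H5 trans to C10 methyl; C9 epimers) | CCOC(=O)C[C@H]1C(C)(C)CCC[C@]1(C)C1(OCC)CC[C@@](CC=C)(CO[Si](C)(C)C(C)(C)C)O1
F3 | step 11 | (R)-2-acetyl-2,6,6-trimethylcyclohexan-1-one | CC(=O)[C@@]1(C)CCCC(C)(C)C1=O
F4 | step 11 | lactol (2-hydroxyoxolane at C9; C9 epimers) | O=C1C(C)(C)CCC[C@]1(C)C1(O)CC[C@@](CC=C)(CO[Si](C)(C)C(C)(C)C)O1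
F5 | step 11 | ethyl ketal (2-ethoxyoxolane at C9; C9 epimers) | O=C1C(C)(C)CCC[C@]1(C)C1(OCC)CC[C@@](CC=C)(CO[Si](C)(C)C(C)(C)C)O1
F6 | step 11 | ethoxyalkynyl carbinol of F5 (C5 epimers) | CCOC#CC1(O)C(C)(C)CCC[C@]1(C)C1(OCC)CC[C@@](CC=C)(CO[Si](C)(C)C(C)(C)C)O1
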